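(All runs are calculated for substances that don't exist; scatter was added.)

Which flask, red or blue, ends with the larger share of target among target, isomer of the product and side product?

| flask | starting material | temperature | remark | time |
|---|---|---|---|---|
| Sunday's | 0.15 M | 55 °C | run made earlier |  |
| Saturday's | 0.33 M | 70 °C | run made earlier |  |
| red | 0.22 M | 80 °C |  | 2.5 min |
| blue | 0.22 M | 60 °C |  | 2.5 min |

| run | time / min | target / % | isomer of the product / % | side product / % |
|---|---|---|---|---|
| Sunday's | 0.500 | 0 | 0 | 0.5 |
| Sunday's | 0.833 | 0.3 | 0 | 0.2 |
| Sunday's | 1.00 | 0 | 0 | 0 |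
| Sunday's | 1.50 | 0 | 0.1 | 0 |
| Sunday's | 3.00 | 0 | 0.5 | 0.6 |
| Sunday's | 5.00 | 0.7 | 0 | 0.4 |
| Sunday's | 6.00 | 1.6 | 0.3 | 0.2 |
| Saturday's | 0.250 | 0.5 | 0 | 0 |
| Saturday's | 0.417 | 0.1 | 0 | 0.2 |
| Saturday's | 0.500 | 0.2 | 0.6 | 0.1 |
| Saturday's | 0.833 | 0.9 | 0.5 | 0.3 |
| Saturday's | 1.33 | 1.3 | 0.1 | 0.6 |
| Saturday's | 2.00 | 2.3 | 0 | 0.6 |
| Saturday's | 3.00 | 3.8 | 1.0 | 2.1 |

(readings scatter by 0.3 percentage points)

1. the flask that comes out highest in share of target in all that became target or isomer of the product or side product, or "all alike" when all lie within 1.5 percentage points (red / blue / all alike)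
2. share of target in all that became target or isomer of the product or side product, red
3. share of target in all that became target or isomer of the product or side product, blue

- percent here means starting material units held: one side product counts as two
- steps thought possible: starting material -> intermediate; intermediate <-> target; intermediate <-> isomer of the product; starting material + target -> side product

1. Side product forms from starting material and target together. While starting material stays near its charge, that step is pseudo-first-order in target, and side product over target grows with concentration times time.

2. Saturday's last reading gives 0.558 M⁻¹ min⁻¹ for the side number, side product over target divided by starting concentration times time. Sunday's last reading gives 0.139 M⁻¹ min⁻¹, lower, but its side reading of 0.2% carries a scatter of 0.3 percentage points. As read, the hotter run has the higher number.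

3. Red and blue both have a concentration times time of 0.550 M·min. With Saturday's side number and isomer over target, the share is 63.7%. Red is hotter than Saturday's run, so my reckoning puts red below that. With Sunday's values, the share is 79.1%, my figure for blue, which is nearer that temperature.

4. The forecast names blue, with 67% for red and 71% for blue, closer together than my reckoning: “I expect blue slightly higher, but with low confidence.”

5. The flasks give blue: red 47.0%, blue 81.3%.

    starting material → intermediate (k = 0.00310 s⁻¹, Ea = 92.0 kJ mol⁻¹)
    intermediate ⇌ target (K = 0.360, k = 0.0120 s⁻¹, Ea = 98.0 kJ mol⁻¹, ΔH = −30.0 kJ mol⁻¹)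
    intermediate ⇌ isomer of the product (K = 2.80, k = 0.00170 s⁻¹, Ea = 111 kJ mol⁻¹, ΔH = −12.0 kJ mol⁻¹)
    starting material + target → side product (k = 0.0260 M⁻¹ s⁻¹, Ea = 85.0 kJ mol⁻¹)
    (constants at 80 °C)

The side number at the asked time is 1.11 M⁻¹ min⁻¹ in red, higher than the 0.186 M⁻¹ min⁻¹ in blue. Part of the gap between the flasks is the temperature acting on the side step: without it, red minus blue moves from −34 points to −18 points. Blue stands at 81.3% partly because it is read at 2.5 min and not at 25.0 min, where its share is 43.8%.

Blue read at 40 s has, by its side number, side product over target of 0.0272. With isomer over target of 0.114, the share is 87.7%; the computed value is 87.7%.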